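(All runs were computed for substances that don't exist; noise was put on by code.)

With the temperature up from 35 °C to 57 °C, the lead of the left-handed product in the earlier runs shrinks, and amber and red lie on either side of that range.

common to all: left-handed substrate 0.80 M; right-handed substrate 0.80 M; added ligand 6.3 mM
- theta: reagent 0.96 M; free catalyst 0.47 mM; temperature 35 °C; run made earlier
- beta: reagent 0.96 M; free catalyst 0.95 mM; temperature 57 °C; run made earlier
- gamma: reagent 0.96 M; free catalyst 1.9 mM; temperature 35 °C; run made earlier
- amber: reagent 0.960 M; free catalyst 0.50 mM; temperature 65 °C; time 10 h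
- red: reagent 0.960 M; free catalyst 1.8 mM; temperature 25 °C; time 10 h

theta run (percent of the left-handed substrate and right-handed substrate together charged)

| time / h | left-handed product / % | right-handed product / % | left-handed substrate / % |
|---|---|---|---|
| 0.333 | 19 | 3 | 31 |
| 0.667 | 24 | 5 | 25 |
| 1.33 | 31 | 4 | 18 |
| 2.50 | 34 | 7 | 19 |
| 5.00 | 33 | 7 | 17 |

beta run (percent of the left-handed substrate and right-handed substrate together charged)

| time / min | left-handed product / % | right-handed product / % | left-handed substrate / % |
|---|---|---|---|
| 6.00 | 21 | 7 | 28 |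
| 12.0 | 24 | 10 | 24 |
| 25.0 | 28 | 9 | 24 |
| 50.0 | 28 | 12 | 23 |
| 90.0 | 28 | 12 | 21 |

gamma run (percent of the left-handed substrate and right-handed substrate together charged)

| time / h | left-handed product / % | right-handed product / % | left-handed substrate / % |
|---|---|---|---|
| 0.333 | 35 | 7 | 12 |
| 0.667 | 43 | 8 | 11 |
| 1.33 | 44 | 11 | 7 |
| 2.50 | 45 | 10 | 8 |
| 5.00 | 42 | 12 | 4 |

(readings scatter by 1.5 percentage points)

- free catalyst is single-handed; left-handed substrate and right-handed substrate are mirror images of each other, charged as a racemate, each of them at the stated concentration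
- an excess is the difference of the two amounts in percent of their sum
- an excess is below zero if the other one leads

- which of the two ends with the higher excess of left-handed product over right-handed product ("neither" if they lie within 2 percentage points) (amber / red / neither)
- excess of left-handed product over right-handed product at the end, amber
- excess of left-handed product over right-handed product at the end, red

Let ρ be left-handed over right-handed product, summed over the last two readings of a run; the excess is then (ρ−1)/(ρ+1), and this flask is a kinetic resolution. Theta and gamma, both at 35 °C, pool to 4.28, while beta at 57 °C, its free catalyst between theirs, gives less, 2.33. Hence λ = 0.0276 K⁻¹, the fall of ln ρ per degree.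

Amber is hotter than beta, so if the trend holds, its excess lies below beta's 40.0%. That is the upper bound. For the lower bound, beta's readings are moved one scatter against the lead: ρ drops to 1.96, the slope steepens to 0.0354 K⁻¹, and amber reaches ρ = 1.48, an excess of 19.3%.

My own reckoning takes λ as it stands. Amber gets ρ = 1.87, an excess of 30.4%. Red at 25 °C gets ρ = 5.63, an excess of 69.9%.

The forecast names red, with 33% for amber and 67% for red, holding that “the catalyst is dying”. Its amber sits inside the bracket, higher than my figure, and its red lower.

The flasks give red as the higher: amber 24.7%, red 69.1%.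

    free catalyst + left-handed substrate ⇌ catalyst intermediate A (K = 1.93 L mol⁻¹, k = 307 L mol⁻¹ min⁻¹, Ea = 49.0 kJ mol⁻¹, ΔH = −20.0 kJ mol⁻¹)
    free catalyst + right-handed substrate ⇌ catalyst intermediate B (K = 0.320 L mol⁻¹, k = 22.1 L mol⁻¹ min⁻¹, Ea = 62.0 kJ mol⁻¹, ΔH = 26.0 kJ mol⁻¹)
    reagent + catalyst intermediate A → free catalyst + left-handed product (k = 84.7 L mol⁻¹ min⁻¹, Ea = 48.0 kJ mol⁻¹)
    reagent + catalyst intermediate B → free catalyst + right-handed product (k = 37.0 L mol⁻¹ min⁻¹, Ea = 49.0 kJ mol⁻¹)
    free catalyst + added ligand ⇌ idle complex (K = 35.3 L mol⁻¹, k = 3.00 L mol⁻¹ min⁻¹, Ea = 49.0 kJ mol⁻¹, ΔH = −42.0 kJ mol⁻¹)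
    2 reagent → self-condensation product (k = 0.00638 L mol⁻¹ min⁻¹, Ea = 75.0 kJ mol⁻¹)
    (constants at 25 °C)

Amber's excess means ρ = 1.66, below the 1.87 reckoned. In amber at 0.0406 h, free catalyst goes forward to catalyst intermediate A 6.8 times as fast as to catalyst intermediate B, but A falls back 15 times faster than it goes on and B 2.8 times, so what passes on stands at a ratio of 1.68. Carried by λ from beta to a repeat of amber at 50 °C, ρ reads 2.83, an excess of 47.8%, and that flask ends at 48.7%.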